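## Retrosynthetic overview

1. Target ⇐ macrocyclic β-hydroxy enone (C3–OH, C1=O): one Evans–Tishchenko reduction with acetaldehyde sets C1 and places the acetate on O3.
2. Ten-membered ring (formed second) ⇐ Nozaki–Hiyama–Kishi closure of C1–C10 from an aldehyde and a Z-alkenyl iodide, then oxidation to the enone.
3. Lactone ring (formed first) ⇐ oxidative lactonisation of a 2-methylene-1,4-diol. Its C6 carbinol and the C8 angelate come from the proposed Evans–Tishchenko reduction with angelaldehyde.
4. Open-chain β-hydroxy enone ⇐ alkenylmagnesium addition to a Weinreb amide (C5–C6); C7/C8 from an Evans syn-aldol with (Z)-3-iodobut-2-enal.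
5. C1–C5 piece ⇐ Noyori transfer hydrogenation (C3) and anti-carbomagnesiation/iodination (Z-C4=C5).

Assumption: position labels follow the ten-membered ring (C1 = CH(OH), C2 = CH2, C3 = CH(OAc), C4 = C(CH3), C5 = CH, C6 = lactone O–CH, C7 = ring-fusion CH, C8 = CH(O-angeloyl), C9 = CH, C10 = C(CH3), C11 = C(=CH2), C12 = lactone C=O, C13 = exocyclic CH2); in these labels the target is 1S,3S,6R,7R,8R,4Z,9Z with a cis-fused lactone, the SMILES are authoritative, and lithium (trimethylsilyl)acetylide solution and methyl angelate are taken as purchasable.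

## Route

Step 1
Reactants: 1 but-2-yn-1-ol
Product: 3 (Z)-3-iodobut-2-en-1-ol, via cyclic alkenylalanate 2 (not isolated)
Conditions: NaAlH2(OCH2CH2OMe)2, THF, 0 °C to rt; then I2, −78 °C to 0 °C
Reagents that add atoms: iodine, [I][I]
Why: hydroxyl-directed trans-hydroalumination places aluminium on the distal alkyne carbon cis to the CH2O group, and iodinolysis with retention gives the Z iodide (Corey-type reductive iodination of a propargylic alcohol).

Step 2
Reactants: 3 (Z)-3-iodobut-2-en-1-ol
Product: 4 (Z)-3-iodobut-2-enal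
Conditions: MnO2, CH2Cl2, rt, dark; filtered and used at once
Reagents that add atoms: none
Why: neutral allylic oxidation with MnO2 keeps the Z geometry of the β-iodo enal.

Step 3
Reactants: 5 2-methylprop-2-en-1-ol
Product: 7 3-(hydroxymethyl)but-3-enoic acid, via dilithio dianion 6 (not isolated)
Conditions: n-BuLi (2.1 equiv), TMEDA, Et2O, 0 °C to rt; then CO2, −78 °C; cold aq. HCl to pH 3
Reagents that add atoms: carbon dioxide, O=C=O
Why: O,C-dilithiation of methallyl alcohol gives a symmetrical allyl anion whose carboxylation can only give this acid (carboxylation of an allyllithium).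

Step 4
Reactants: 7 3-(hydroxymethyl)but-3-enoic acid
Product: 9 3-{[(tert-butyldimethylsilyl)oxy]methyl}but-3-enoic acid, via silyl ester 8 (not isolated)
Conditions: TBSCl (2.3 equiv), imidazole, DMF, rt; then K2CO3, MeOH/THF/H2O, rt; citric acid to pH 4
Reagents that add atoms: tert-butyldimethylsilyl chloride, CC(C)(C)[Si](C)(C)Cl
Why: bis-silylation followed by selective hydrolysis of the labile silyl ester leaves the silyl ether (standard protection of a hydroxy acid).

Step 5
Reactants: 9 3-{[(tert-butyldimethylsilyl)oxy]methyl}but-3-enoic acid; 10 (S)-4-benzyloxazolidin-2-one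
Product: 12 (S)-4-benzyl-3-(3-{[(tert-butyldimethylsilyl)oxy]methyl}but-3-enoyl)oxazolidin-2-one, via mixed pivalic anhydride 11 (not isolated)
Conditions: t-BuCOCl, Et3N, THF, −20 °C; then 10, LiCl, −20 °C to rt
Reagents that add atoms: none
Why: N-acylation through the mixed anhydride with LiCl/Et3N avoids strong base, so the β,γ-double bond does not move into conjugation.

Step 6
Reactants: 12 (S)-4-benzyl-3-(3-{[(tert-butyldimethylsilyl)oxy]methyl}but-3-enoyl)oxazolidin-2-one; 4 (Z)-3-iodobut-2-enal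
Product: 14 (S)-4-benzyl-3-[(2S,3S,4Z)-2-(3-{[(tert-butyldimethylsilyl)oxy]}prop-1-en-2-yl)-3-hydroxy-5-iodohex-4-enoyl]oxazolidin-2-one, via boron Z-enolate 13 (not isolated)
Conditions: Bu2BOTf, i-Pr2NEt, CH2Cl2, −78 to 0 °C; then 4, −78 to 0 °C; pH 7 buffer (KH2PO4/K2HPO4), MeOH, H2O2, 0 °C
Reagents that add atoms: none
Why: Evans syn-aldol through the Zimmerman–Traxler chair of the Z boron enolate, with the aldehyde on the face away from the benzyl group, sets C7 and C8 (7S,8S in this compound, 7,8-syn).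

Step 7
Reactants: 14 the aldol adduct
Product: 15 (2S,3S,4Z)-2-(3-{[(tert-butyldimethylsilyl)oxy]}prop-1-en-2-yl)-3-hydroxy-5-iodo-N-methoxy-N-methylhex-4-enamide
Conditions: MeNHOMe·HCl, AlMe3, CH2Cl2, −15 °C to rt; aq. potassium sodium tartrate
Reagents that add atoms: N,O-dimethylhydroxylamine hydrochloride, CNOC.Cl
Why: aluminium-amide transamination of a β-hydroxy imide is assisted by the free hydroxyl and does not touch C7 (Weinreb amide formation).

Step 8
Reactants: 16 methyl 3,3-dimethoxypropanoate; 17 lithium (trimethylsilyl)acetylide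
Product: 19 5,5-dimethoxy-1-(trimethylsilyl)pent-1-yn-3-one, via Weinreb amide 18 (not isolated)
Conditions: MeNHOMe·HCl, i-PrMgCl, THF, −20 °C; then 17, −20 to 0 °C; aq. NH4Cl
Reagents that add atoms: none
Why: the ester is converted in the flask into its Weinreb amide, whose chelated adduct with the acetylide collapses only on work-up, giving the ynone without over-addition (Weinreb ketone synthesis).

Step 9
Reactants: 19 5,5-dimethoxy-1-(trimethylsilyl)pent-1-yn-3-one
Product: 21 (S)-5,5-dimethoxypent-1-yn-3-ol, via silylated alcohol 20 (not isolated)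
Conditions: RuCl[(S,S)-TsDPEN](p-cymene) (1 mol %), i-PrOH, rt; then K2CO3, MeOH, rt
Reagents that add atoms: none
Why: Noyori asymmetric transfer hydrogenation of an alkynyl ketone, with the alkyne in the place of the aryl group in the transition state, gives the (S) carbinol (C3) with the (S,S) catalyst; methanolysis then removes the silyl group.

Step 10
Reactants: 21 (S)-5,5-dimethoxypent-1-yn-3-ol
Product: 23 (1Z,3S)-1-iodo-5,5-dimethoxy-2-methylpent-1-en-3-ol, via magnesium chelate 22 (not isolated)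
Conditions: MeMgBr (3 equiv), CuI (0.2 equiv), THF, −20 °C to rt; then I2, −78 to 0 °C
Reagents that add atoms: methylmagnesium bromide, C[Mg]Br; iodine, [I][I]
Why: alkoxide-directed, CuI-catalysed anti-carbomagnesiation (Duboudin reaction) adds methyl to the proximal alkyne carbon and leaves magnesium on the terminal carbon cis to the carbinol in a five-membered chelate; iodinolysis with retention gives the Z iodide (C4=C5).

Step 11
Reactants: 23 (1Z,3S)-1-iodo-5,5-dimethoxy-2-methylpent-1-en-3-ol
Product: 24 1-({[(1Z,3S)-1-iodo-5,5-dimethoxy-2-methylpent-1-en-3-yl]oxy}methyl)-4-methoxybenzene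
Conditions: NaH, 4-MeOC6H4CH2Cl, Bu4NI (cat.), THF/DMF, 0 °C to rt
Reagents that add atoms: 4-methoxybenzyl chloride, COc1ccc(CCl)cc1
Why: Williamson etherification under basic conditions leaves the acetal and the alkenyl iodide untouched (C4 carries no hydrogen, so no elimination).

Step 12
Reactants: 24 the PMB-protected alkenyl iodide; 15 the Weinreb amide
Product: 26 open-chain β-hydroxy enone (3S,7S,8S,4Z,9Z), via alkenylmagnesium chloride 25 (not isolated)
Conditions: 24, i-PrMgCl·LiCl, THF, −20 °C; separately 15, i-PrMgCl (1.0 equiv), THF, −78 °C; then 25, −78 to −10 °C; aq. NH4Cl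
Reagents that add atoms: none
Why: iodine–magnesium exchange keeps the Z geometry, and the alkenylmagnesium adds to the Weinreb amide (alkoxide formed first, which shields C7 from enolisation) to give a stable chelate that releases the Z enone only on work-up (Weinreb ketone synthesis).

Step 13
Reactants: 27 methyl (Z)-2-methylbut-2-enoate (methyl angelate)
Product: 28 (Z)-2-methylbut-2-en-1-ol
Conditions: i-Bu2AlH (2.2 equiv), CH2Cl2, −78 °C; aq. potassium sodium tartrate
Reagents that add atoms: none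
Why: 1,2-reduction of the enoate by the aluminium hydride does not touch the Z double bond.

Step 14
Reactants: 28 (Z)-2-methylbut-2-en-1-ol
Product: 29 (Z)-2-methylbut-2-enal (angelaldehyde)
Conditions: MnO2, pentane/CH2Cl2, 0 °C, dark; cold solution used at once
Reagents that add atoms: none
Why: neutral, low-temperature allylic oxidation avoids acid-promoted isomerisation to the E aldehyde.

Step 15
Reactants: 26 open-chain β-hydroxy enone; 29 (Z)-2-methylbut-2-enal
Product: 30 C8 angelate C6 alcohol (3S,6R,7R,8S,4Z,9Z)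
Conditions: SmI2 (0.3 equiv, premixed with 29), 29 (6 equiv), THF, −10 °C, dark; aq. NaHCO3
Reagents that add atoms: none
Why: Proposed new method: an Evans–Tishchenko reduction in which the hydride donor is the (Z)-enal 29; its hemiacetal at the C8 hydroxyl, held together with the C6 ketone on trivalent samarium in a chair-like six-membered transition state, delivers the formyl hydrogen intramolecularly to C6 (sets 6R) and collapses to the C8 angelate, so one step sets the stereocentre and places the angeloyl group on the correct oxygen; the closest known reaction is the SmI2-catalysed Evans–Tishchenko reduction of β-hydroxy ketones with saturated or aryl aldehydes, and the new element is an α,β-unsaturated (Z)-aldehyde as donor, which should work because hydride transfer is intramolecular and fast relative to Z-to-E isomerisation at −10 °C.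

Step 16
Reactants: 30 C8 angelate C6 alcohol
Product: 31 C6,C12-diol C8 angelate (3S,6R,7R,8S)
Conditions: HF·pyridine, pyridine, THF, 0 °C
Reagents that add atoms: none
Why: buffered fluoride cleaves the primary allylic silyl ether while the acetal, PMB ether and angelate survive and acyl migration is suppressed.

Step 17
Reactants: 31 C6,C12-diol C8 angelate
Product: 32 cis-fused α-methylene-γ-butyrolactone with acetal and alkenyl iodide arms (3S,6R,7R,8S)
Conditions: TEMPO (0.2 equiv), PhI(OAc)2 (3 equiv), CH2Cl2, rt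
Reagents that add atoms: none
Why: the oxoammonium oxidant takes the primary allylic alcohol to the enal, the C6 hydroxyl closes to the lactol and this is oxidised to the lactone (oxidative lactonisation of a 2-methylene-1,4-diol); no stereocentre changes, and the cis fusion follows from the C6/C7 relationship set in steps 6 and 15.

Step 18
Reactants: 32 the lactone acetal
Product: 33 the lactone aldehyde (C1 aldehyde, 3S,6R,7R,8S)
Conditions: LiBF4, MeCN/H2O (50:1), rt
Reagents that add atoms: water, O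
Why: mild Lewis-acid hydrolysis of the dimethyl acetal spares the allylic PMB ether, the esters and the alkenyl iodide.

Step 19
Reactants: 33 the lactone aldehyde
Product: 34 macrocyclic C1 alcohol (mixture of C1 epimers; 3S,6R,7R,8R)
Conditions: CrCl2 (8 equiv), NiCl2 (0.05 equiv), DMSO/THF (3:1), 0.002 M, rt, slow addition
Reagents that add atoms: none
Why: Nozaki–Hiyama–Kishi coupling, in which the alkenylchromium formed with retention of the Z geometry adds only to the aldehyde (esters and the methylene lactone are inert) and closes the ten-membered ring; the C1 configuration is not controlled here and is erased in step 20.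

Step 20
Reactants: 34 macrocyclic C1 alcohol
Product: 35 macrocyclic C1 ketone (3S,6R,7R,8R)
Conditions: Dess–Martin periodinane, NaHCO3, CH2Cl2, 0 °C to rt
Reagents that add atoms: none
Why: buffered Dess–Martin oxidation converges both C1 epimers to the Z enone without epimerising C7 or isomerising the angelate.

Step 21
Reactants: 35 macrocyclic C1 ketone
Product: 36 macrocyclic β-hydroxy enone (C3–OH, C1=O; 3S,6R,7R,8R)
Conditions: DDQ, CH2Cl2/pH 7 buffer (KH2PO4/K2HPO4), 0 °C
Reagents that add atoms: none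
Why: oxidative cleavage of the electron-rich benzyl ether under neutral conditions avoids dehydration or retro-aldol opening of the β-hydroxy ketone.

Step 22
Reactants: 36 macrocyclic β-hydroxy enone
Product: 37 CNP0319825.3 (target)
Conditions: SmI2 (0.3 equiv, premixed with MeCHO), MeCHO (10 equiv), THF, −10 °C; aq. NaHCO3
Reagents that add atoms: acetaldehyde, CC=O
Why: Evans–Tishchenko reduction, in which the samarium-bound hemiacetal on O3 delivers hydride to the C1 ketone through a chair transition state to give the 1,3-anti product (sets 1S) and leaves the acetate on O3 with O1 free, exactly the pattern of the target.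

## Compound list

1 | but-2-yn-1-ol | CC#CCO | starting material
2 | sodium 2,2-bis(2-methoxyethoxy)-3-methyl-2,5-dihydro-1,2-oxaluminol-2-uide (cyclic alkenylalanate) | CC1=CCO[Al-]1(OCCOC)OCCOC.[Na+] | intermediate
3 | (Z)-3-iodobut-2-en-1-ol | OC/C=C(/C)I | intermediate
4 | (Z)-3-iodobut-2-enal | O=C/C=C(/C)I | intermediate
5 | 2-methylprop-2-en-1-ol | C=C(C)CO | starting material
6 | lithium 2-(lithiomethyl)prop-2-en-1-olate (dilithio dianion) | [Li]CC(=C)CO[Li] | intermediate
7 | 3-(hydroxymethyl)but-3-enoic acid | C=C(CO)CC(=O)O | intermediate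
8 | tert-butyldimethylsilyl 3-{[(tert-butyldimethylsilyl)oxy]methyl}but-3-enoate | C=C(CO[Si](C)(C)C(C)(C)C)CC(=O)O[Si](C)(C)C(C)(C)C | intermediate
9 | 3-{[(tert-butyldimethylsilyl)oxy]methyl}but-3-enoic acid | C=C(CO[Si](C)(C)C(C)(C)C)CC(=O)O | intermediate
10 | (S)-4-benzyloxazolidin-2-one | O=C1N[C@@H](Cc2ccccc2)CO1 | starting material
11 | mixed anhydride of 9 with pivalic acid | C=C(CO[Si](C)(C)C(C)(C)C)CC(=O)OC(=O)C(C)(C)C | intermediate
12 | (S)-4-benzyl-3-(3-{[(tert-butyldimethylsilyl)oxy]methyl}but-3-enoyl)oxazolidin-2-one | C=C(CO[Si](C)(C)C(C)(C)C)CC(=O)N1C(=O)OC[C@@H]1Cc1ccccc1 | intermediate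
13 | dibutylboron (Z)-enolate of 12 | C=C(CO[Si](C)(C)C(C)(C)C)/C=C(\OB(CCCC)CCCC)N1C(=O)OC[C@@H]1Cc1ccccc1 | intermediate
14 | (S)-4-benzyl-3-[(2S,3S,4Z)-2-(3-{[(tert-butyldimethylsilyl)oxy]}prop-1-en-2-yl)-3-hydroxy-5-iodohex-4-enoyl]oxazolidin-2-one | C=C(CO[Si](C)(C)C(C)(C)C)[C@H](C(=O)N1C(=O)OC[C@@H]1Cc1ccccc1)[C@H](O)/C=C(/C)I | intermediate
15 | (2S,3S,4Z)-2-(3-{[(tert-butyldimethylsilyl)oxy]}prop-1-en-2-yl)-3-hydroxy-5-iodo-N-methoxy-N-methylhex-4-enamide | C=C(CO[Si](C)(C)C(C)(C)C)[C@H](C(=O)N(C)OC)[C@H](O)/C=C(/C)I | intermediate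
16 | methyl 3,3-dimethoxypropanoate | COC(OC)CC(=O)OC | starting material
17 | lithium (trimethylsilyl)acetylide | [Li]C#C[Si](C)(C)C | starting material
18 | N-methoxy-3,3-dimethoxy-N-methylpropanamide | COC(OC)CC(=O)N(C)OC | intermediate
19 | 5,5-dimethoxy-1-(trimethylsilyl)pent-1-yn-3-one | COC(OC)CC(=O)C#C[Si](C)(C)C | intermediate
20 | (S)-5,5-dimethoxy-1-(trimethylsilyl)pent-1-yn-3-ol | COC(OC)C[C@H](O)C#C[Si](C)(C)C | intermediate
21 | (S)-5,5-dimethoxypent-1-yn-3-ol | COC(OC)C[C@H](O)C#C | intermediate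
22 | (S)-5-(2,2-dimethoxyethyl)-4-methyl-2,5-dihydro-1,2-oxamagnesole (cyclic alkenylmagnesium alkoxide) | COC(OC)C[C@@H]1O[Mg]C=C1C | intermediate
23 | (1Z,3S)-1-iodo-5,5-dimethoxy-2-methylpent-1-en-3-ol | COC(OC)C[C@H](O)/C(C)=C\I | intermediate
24 | 1-({[(1Z,3S)-1-iodo-5,5-dimethoxy-2-methylpent-1-en-3-yl]oxy}methyl)-4-methoxybenzene | COC(OC)C[C@H](OCc1ccc(OC)cc1)/C(C)=C\I | intermediate
25 | chloro{(1Z,3S)-5,5-dimethoxy-3-[(4-methoxybenzyl)oxy]-2-methylpent-1-en-1-yl}magnesium | COC(OC)C[C@H](OCc1ccc(OC)cc1)/C(C)=C\[Mg]Cl | intermediate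
26 | open-chain β-hydroxy enone (3S,7S,8S,4Z,9Z): C1 dimethyl acetal, C3 PMB ether, C6 ketone, C7 bearing C(=CH2)CH2OTBS, C8 free OH, iodine on C10 | COC(OC)C[C@H](OCc1ccc(OC)cc1)/C(C)=C\C(=O)[C@@H](C(=C)CO[Si](C)(C)C(C)(C)C)[C@H](O)/C=C(/C)I | intermediate
27 | methyl (Z)-2-methylbut-2-enoate (methyl angelate) | C/C=C(/C)C(=O)OC | starting material
28 | (Z)-2-methylbut-2-en-1-ol | C/C=C(/C)CO | intermediate
29 | (Z)-2-methylbut-2-enal (angelaldehyde) | C/C=C(/C)C=O | intermediate
30 | as 26 but C6 (R)-alcohol and C8 angelate, anti to each other (3S,6R,7R,8S,4Z,9Z) | COC(OC)C[C@H](OCc1ccc(OC)cc1)/C(C)=C\[C@@H](O)[C@@H](C(=C)CO[Si](C)(C)C(C)(C)C)[C@H](OC(=O)/C(C)=C\C)/C=C(/C)I | intermediate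
31 | as 30 with free C12 primary alcohol (C6,C12-diol, C8 angelate) | COC(OC)C[C@H](OCc1ccc(OC)cc1)/C(C)=C\[C@@H](O)[C@@H](C(=C)CO)[C@H](OC(=O)/C(C)=C\C)/C=C(/C)I | intermediate
32 | cis-fused α-methylene-γ-butyrolactone (O6–C12) carrying at C6 the (Z)-C5=C4(CH3)–C3H(OPMB)–CH2–CH(OMe)2 arm and at C7 the CH(O-angeloyl)–CH=C(CH3)I arm (3S,6R,7R,8S) | COC(OC)C[C@H](OCc1ccc(OC)cc1)/C(C)=C\[C@H]1OC(=O)C(=C)[C@H]1[C@H](OC(=O)/C(C)=C\C)/C=C(/C)I | intermediate
33 | as 32 with C1 aldehyde in place of the acetal | O=CC[C@H](OCc1ccc(OC)cc1)/C(C)=C\[C@H]1OC(=O)C(=C)[C@H]1[C@H](OC(=O)/C(C)=C\C)/C=C(/C)I | intermediate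
34 | macrocycle: target skeleton with C1–OH as a mixture of epimers and C3 PMB ether (3S,6R,7R,8R,4Z,9Z) | C=C1C(=O)O[C@@H]2/C=C(/C)[C@@H](OCc3ccc(OC)cc3)CC(O)/C(C)=C\[C@@H](OC(=O)/C(C)=C\C)[C@H]12 | intermediate
35 | macrocyclic C1 ketone, C3 PMB ether (3S,6R,7R,8R) | C=C1C(=O)O[C@@H]2/C=C(/C)[C@@H](OCc3ccc(OC)cc3)CC(=O)/C(C)=C\[C@@H](OC(=O)/C(C)=C\C)[C@H]12 | intermediate
36 | macrocyclic β-hydroxy enone: C1 ketone, C3 free (S)-alcohol (3S,6R,7R,8R) | C=C1C(=O)O[C@@H]2/C=C(/C)[C@@H](O)CC(=O)/C(C)=C\[C@@H](OC(=O)/C(C)=C\C)[C@H]12 | intermediate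
37 | CNP0319825.3 (1S,3S,6R,7R,8R,4Z,9Z): 3-acetate, 8-angelate, 1-alcohol, cis-fused 6,12-lactone | C=C1C(=O)O[C@@H]2/C=C(/C)[C@@H](OC(C)=O)C[C@H](O)/C(C)=C\[C@@H](OC(=O)/C(C)=C\C)[C@H]12 | target

## Step count and risks

Total step count: 22. Longest linear sequence: 14 steps (steps 3, 4, 5, 6, 7, 12, 15, 16, 17, 18, 19, 20, 21, 22).

The three steps most likely to fail:

Step 15 (the proposed new Evans–Tishchenko reduction with angelaldehyde). The enal may be a poor hydride donor, may isomerise to the E (tiglate) series on samarium, or the substrate may undergo retro-aldol cleavage. The fallback uses known chemistry only and sets out from 26. A standard Evans–Tishchenko reduction with acetaldehyde (SmI2, MeCHO, THF, −10 °C) gives the C8 acetate C6 alcohol F1 with the same anti stereochemistry. The C6 hydroxyl is silylated (Et3SiOTf, 2,6-lutidine, −78 °C) to the triethylsilyl ether F2. The acetate is removed (K2CO3, MeOH, 0 °C) to the C8 alcohol F3. This is esterified with angelic acid under Yamaguchi conditions (2,4,6-trichlorobenzoyl chloride, Et3N, toluene, 80 °C, no DMAP) to the C8 angelate F4. HF·pyridine then removes both silyl groups, and the fallback comes back to the route at diol 31.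

Step 19 (Nozaki–Hiyama–Kishi closure of the ten-membered ring). Ring strain, oligomerisation or nickel-mediated ionisation of the allylic angelate could defeat it. The fallback closes the same bond as a ketone by an intramolecular Stille acylation and sets out from 32. Iodine is exchanged for tin (Me3SnSnMe3, Pd(PPh3)4, toluene, 80 °C) to give the alkenylstannane acetal F5. Hydrolysis (LiBF4, wet MeCN) gives the stannyl aldehyde F6. Pinnick oxidation (NaClO2, NaH2PO4, 2-methylbut-2-ene) gives the stannyl acid F7. 1-Chloro-N,N,2-trimethylprop-1-en-1-amine converts it to the acid chloride F8, which is cyclised at high dilution (Pd2(dba)3, AsPh3, toluene, 60 °C). This gives the enone directly, and the fallback comes back at 35.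

Step 22 (final Evans–Tishchenko reduction on the macrocycle). The transannular geometry may not allow the chelated chair, and acyl migration, retro-aldol ring opening or reduction of the methylene lactone may compete. The fallback sets C1 by reagent control and sets out from 35. Reduction with (R)-2-methyl-CBS-oxazaborolidine and catecholborane (toluene, −78 °C; the alkenyl group acts as the large substituent) gives the (1S)-alcohol F9. Silylation (Et3SiCl, imidazole) gives the C1 triethylsilyl ether F10. DDQ removes the PMB group to give the C3 alcohol F11. Acetylation (Ac2O, pyridine, DMAP) gives the C3 acetate F12. HF·pyridine then frees O1, and the fallback comes back at the target 37.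

Further compounds

F1 | step 15 | as 30 but with an acetate instead of the angelate on O8 (C6 free alcohol) | COC(OC)C[C@H](OCc1ccc(OC)cc1)/C(C)=C\[C@@H](O)[C@@H](C(=C)CO[Si](C)(C)C(C)(C)C)[C@H](OC(C)=O)/C=C(/C)I
F2 | step 15 | F1 with O6 as triethylsilyl ether | COC(OC)C[C@H](OCc1ccc(OC)cc1)/C(C)=C\[C@@H](O[Si](CC)(CC)CC)[C@@H](C(=C)CO[Si](C)(C)C(C)(C)C)[C@H](OC(C)=O)/C=C(/C)I
F3 | step 15 | F2 with free C8 alcohol | COC(OC)C[C@H](OCc1ccc(OC)cc1)/C(C)=C\[C@@H](O[Si](CC)(CC)CC)[C@@H](C(=C)CO[Si](C)(C)C(C)(C)C)[C@H](O)/C=C(/C)I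
F4 | step 15 | F3 with O8 angelate | COC(OC)C[C@H](OCc1ccc(OC)cc1)/C(C)=C\[C@@H](O[Si](CC)(CC)CC)[C@@H](C(=C)CO[Si](C)(C)C(C)(C)C)[C@H](OC(=O)/C(C)=C\C)/C=C(/C)I
F5 | step 19 | 32 with trimethylstannyl in place of iodine | COC(OC)C[C@H](OCc1ccc(OC)cc1)/C(C)=C\[C@H]1OC(=O)C(=C)[C@H]1[C@H](OC(=O)/C(C)=C\C)/C=C(/C)[Sn](C)(C)C
F6 | step 19 | F5 with C1 aldehyde | O=CC[C@H](OCc1ccc(OC)cc1)/C(C)=C\[C@H]1OC(=O)C(=C)[C@H]1[C@H](OC(=O)/C(C)=C\C)/C=C(/C)[Sn](C)(C)C
F7 | step 19 | F5 with C1 carboxylic acid | OC(=O)C[C@H](OCc1ccc(OC)cc1)/C(C)=C\[C@H]1OC(=O)C(=C)[C@H]1[C@H](OC(=O)/C(C)=C\C)/C=C(/C)[Sn](C)(C)C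
F8 | step 19 | F5 with C1 acid chloride | ClC(=O)C[C@H](OCc1ccc(OC)cc1)/C(C)=C\[C@H]1OC(=O)C(=C)[C@H]1[C@H](OC(=O)/C(C)=C\C)/C=C(/C)[Sn](C)(C)C
F9 | step 22 | macrocyclic (1S)-alcohol with C3 PMB ether | C=C1C(=O)O[C@@H]2/C=C(/C)[C@@H](OCc3ccc(OC)cc3)C[C@H](O)/C(C)=C\[C@@H](OC(=O)/C(C)=C\C)[C@H]12
F10 | step 22 | F9 with O1 as triethylsilyl ether | C=C1C(=O)O[C@@H]2/C=C(/C)[C@@H](OCc3ccc(OC)cc3)C[C@H](O[Si](CC)(CC)CC)/C(C)=C\[C@@H](OC(=O)/C(C)=C\C)[C@H]12
F11 | step 22 | F10 with free C3 alcohol | C=C1C(=O)O[C@@H]2/C=C(/C)[C@@H](O)C[C@H](O[Si](CC)(CC)CC)/C(C)=C\[C@@H](OC(=O)/C(C)=C\C)[C@H]12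
F12 | step 22 | F11 with O3 acetate | C=C1C(=O)O[C@@H]2/C=C(/C)[C@@H](OC(C)=O)C[C@H](O[Si](CC)(CC)CC)/C(C)=C\[C@@H](OC(=O)/C(C)=C\C)[C@H]12
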